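**Retrosynthetic overview**
1. The C2–CH2–C2' bridge is made last, by condensing two molecules of the naphthalenone monomer 13 with formaldehyde at the enol carbon C2 of ring B.
2. Ring B of the monomer (C1–C2–C3–C4–C4a–C8a) is opened at C4–C4a. The C4 tertiary radical that closes this bond is released by oxidative β-scission of a 1-aryl-3,3-diethoxy-2,2-dimethylcyclobutanol (9), a strain-release ring expansion from cyclobutanol to tetralone.
3. Enabling feature: in ring B the aryl ketone carbon C1 and the quaternary C4 are 1,4-related through C2–C3, so they can be tied by a temporary C1–C4 bond in a four-membered ring that carries C3 as a ketal. C4a is the only unsubstituted ortho carbon of ring A and lies ortho to the C1 carbonyl and para to the C7 acetyl.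
4. Cyclobutanol 9 comes from aryllithium addition to cyclobutanone 4 (dimethylketene plus ketene diethyl acetal, [2+2]), then ortho-lithiation and acetylation between the two methoxy groups.
5. Ring order: ring A is bought; the temporary cyclobutane is made in step 1; ring B in step 4; the two halves are joined in step 6.

Key step: step 4

Remark: the target has no stereocenter. Compounds 7 and 9 are racemic, and their single carbinol stereocenter is erased in step 4. The enolised β-diketones are written as the 3-hydroxy-1-oxo tautomers.

**Step 1**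
Reactants: 1 2-bromo-2-methylpropanoyl bromide; 2 1,1-diethoxyethene (ketene diethyl acetal)
Product: 4 3,3-diethoxy-2,2-dimethylcyclobutan-1-one, via dimethylketene 3 (not isolated)
Conditions: Zn dust, EtOAc, reduced pressure (3 carried over under N2 as an EtOAc solution); then 2, Et2O, 0 °C → rt
Reagents that add atoms: none
Why: Zinc dehalogenation of the α-bromoacyl bromide should give dimethylketene free of acyl halide, and its thermal [2+2] cycloaddition with the electron-rich ketene acetal should join the ketene carbonyl carbon to the acetal CH2 terminus, which places the ketal carbon next to the CMe2 carbon; no stereocenter is formed.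

**Step 2**
Reactants: 5 1-bromo-2,4-dimethoxybenzene; 4 3,3-diethoxy-2,2-dimethylcyclobutan-1-one
Product: 7 1-(2,4-dimethoxyphenyl)-3,3-diethoxy-2,2-dimethylcyclobutan-1-ol (racemic), via 2,4-dimethoxyphenyllithium 6 (not isolated)
Conditions: n-BuLi, THF, −78 °C; then 4, −78 → −20 °C; H2O quench (no acid)
Reagents that add atoms: none
Why: Bromine–lithium exchange followed by 1,2-addition to the strained cyclobutanone, where enolisation toward a cyclobutene is disfavoured; the carbinol stereocenter forms as a racemate and is of no consequence.

**Step 3**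
Reactants: 7 1-(2,4-dimethoxyphenyl)-3,3-diethoxy-2,2-dimethylcyclobutan-1-ol
Product: 9 1-[3-(3,3-diethoxy-1-hydroxy-2,2-dimethylcyclobutyl)-2,6-dimethoxyphenyl]ethan-1-one (racemic), via dilithiated alkoxide 8 (not isolated)
Conditions: n-BuLi (2.3 equiv), TMEDA, THF, 0 °C → rt; then MeC(O)N(OMe)Me, −78 → 0 °C; H2O
Reagents that add atoms: N-methoxy-N-methylacetamide, CC(=O)N(C)OC
Why: Directed ortho-metalation: after the alcohol is deprotonated, the second equivalent of base should remove the doubly activated hydrogen between the two methoxy groups, and acylation with the N-methoxy-N-methylamide stops at the ketone; the ketal and the lithium alkoxide (which has no carbanion-stabilising group for fragmentation) are inert.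

**Step 4**
Reactants: 9 1-[3-(3,3-diethoxy-1-hydroxy-2,2-dimethylcyclobutyl)-2,6-dimethoxyphenyl]ethan-1-one
Product: 12 7-acetyl-3-hydroxy-6,8-dimethoxy-4,4-dimethylnaphthalen-1(4H)-one, via tertiary radical 10 (not isolated), via ketal tetralone 11 (not isolated)
Conditions: AgNO3 (20 mol %), K2S2O8 (3 equiv), pyridine (4 equiv), CH2Cl2/H2O 1:1, 30 °C; aq. Na2S2O3; then 1 M HCl, THF, rt
Reagents that add atoms: water, O
Why: Peroxydisulfate oxidises monovalent silver to divalent silver, which converts the tertiary cyclobutanol of 9 into its alkoxy radical; strain-driven β-scission of the ring bond between the carbinol carbon and the gem-dimethyl carbon gives the aryl ketone and tertiary radical 10, which adds to the only free ortho carbon of ring A (C4a), and base-assisted oxidation of the cyclohexadienyl radical restores the arene to give 11, whose β-keto ketal is hydrolysed in the acid work-up to 12. The closest known reaction type is the oxidative radical ring expansion of 1-arylcyclobutanols to 1-tetralones with AgNO3/K2S2O8 or (NH4)2Ce(NO3)6. Ring B closes by a six-membered homolytic aromatic substitution at the ortho position (6-exo with respect to the C4a–C5 π bond), helped by the Thorpe–Ingold effect of the gem-dimethyl and ketal carbons. No stereocenter is created and the carbinol stereocenter of 9 is erased. The step needs scission toward the CMe2 carbon and not the CH2 carbon, which the tertiary (versus primary) radical and the relief of crowding between the two fully substituted ring carbons should secure, and attack at C4a, which is the sole unsubstituted ortho position and, being ortho to the new C1 ketone and para to the C7 acetyl, is polarity-matched to the nucleophilic radical. The ketal keeps the radical nucleophilic and blocks retro-aldol opening, and the pyridine buffer prevents acid ionisation of the dimethoxybenzylic alcohol.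

**Step 5**
Reactants: 12 7-acetyl-3-hydroxy-6,8-dimethoxy-4,4-dimethylnaphthalen-1(4H)-one
Product: 13 7-acetyl-3,6,8-trihydroxy-4,4-dimethylnaphthalen-1(4H)-one
Conditions: BBr3 (5 equiv), CH2Cl2, −78 °C → rt; then H2O
Reagents that add atoms: none
Why: Lewis-acid cleavage of aryl methyl ethers; both methoxy groups are ortho to a carbonyl (chelation-assisted), and the enolised dione should survive as a boron chelate that is hydrolysed on work-up.

**Step 6**
Reactants: 13 7-acetyl-3,6,8-trihydroxy-4,4-dimethylnaphthalen-1(4H)-one (two molecules)
Product: 15 2,2'-methylenebis[7-acetyl-3,6,8-trihydroxy-4,4-dimethylnaphthalen-1(4H)-one], via methylidene trione 14 (not isolated)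
Conditions: 37% aq. HCHO (0.5 equiv), EtOH/H2O, rt
Reagents that add atoms: formaldehyde, C=O
Why: Knoevenagel condensation of the cyclic β-diketone with formaldehyde gives the 2-methylidene trione 14, which is trapped by Michael addition of a second enol (the classical methylene-bis-1,3-dione formation); C2 of ring B is far more nucleophilic than the acyl-deactivated and peri-hindered C5 of ring A, and half an equivalent of formaldehyde limits the reaction to one bridge.

**Compound list**
1 | 2-bromo-2-methylpropanoyl bromide | CC(C)(Br)C(=O)Br | starting material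
2 | 1,1-diethoxyethene (ketene diethyl acetal) | C=C(OCC)OCC | starting material
3 | dimethylketene | CC(C)=C=O | intermediate
4 | 3,3-diethoxy-2,2-dimethylcyclobutan-1-one | CCOC1(OCC)CC(=O)C1(C)C | intermediate
5 | 1-bromo-2,4-dimethoxybenzene | COc1ccc(Br)c(OC)c1 | starting material
6 | 2,4-dimethoxyphenyllithium | [Li]c1ccc(OC)cc1OC | intermediate
7 | 1-(2,4-dimethoxyphenyl)-3,3-diethoxy-2,2-dimethylcyclobutan-1-ol (racemic) | CCOC1(OCC)CC(O)(c2ccc(OC)cc2OC)C1(C)C | intermediate
8 | lithium 1-(3-lithio-2,4-dimethoxyphenyl)-3,3-diethoxy-2,2-dimethylcyclobutan-1-olate | CCOC1(OCC)CC(O[Li])(c2ccc(OC)c([Li])c2OC)C1(C)C | intermediate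
9 | 1-[3-(3,3-diethoxy-1-hydroxy-2,2-dimethylcyclobutyl)-2,6-dimethoxyphenyl]ethan-1-one (racemic) | CCOC1(OCC)CC(O)(c2ccc(OC)c(C(C)=O)c2OC)C1(C)C | intermediate
10 | 5-(3-acetyl-2,4-dimethoxyphenyl)-3,3-diethoxy-2-methyl-5-oxopentan-2-yl radical | CCOC(OCC)(CC(=O)c1ccc(OC)c(C(C)=O)c1OC)[C](C)C | intermediate
11 | 7-acetyl-3,3-diethoxy-6,8-dimethoxy-4,4-dimethyl-3,4-dihydronaphthalen-1(2H)-one | CCOC1(OCC)CC(=O)c2c(OC)c(C(C)=O)c(OC)cc2C1(C)C | intermediate
12 | 7-acetyl-3-hydroxy-6,8-dimethoxy-4,4-dimethylnaphthalen-1(4H)-one | CC(=O)c1c(OC)cc2c(c1OC)C(=O)C=C(O)C2(C)C | intermediate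
13 | 7-acetyl-3,6,8-trihydroxy-4,4-dimethylnaphthalen-1(4H)-one | CC(=O)c1c(O)cc2c(c1O)C(=O)C=C(O)C2(C)C | intermediate
14 | 7-acetyl-6,8-dihydroxy-4,4-dimethyl-2-methylidenenaphthalene-1,3(2H,4H)-dione | C=C1C(=O)c2c(O)c(C(C)=O)c(O)cc2C(C)(C)C1=O | intermediate
15 | 2,2'-methylenebis[7-acetyl-3,6,8-trihydroxy-4,4-dimethylnaphthalen-1(4H)-one] | CC(=O)c1c(O)cc2c(c1O)C(=O)C(CC1=C(O)C(C)(C)c3cc(O)c(C(C)=O)c(O)c3C1=O)=C(O)C2(C)C | target

**Total step count:** 6
**Longest linear sequence:** 6 steps (1 → 4 → 7 → 9 → 12 → 13 → 15)

**Steps most likely to fail**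

Step 4. The tertiary radical may be oxidised to the cation and lost by elimination, or may attack the ipso carbon with aryl migration, before it closes on C4a. The electron-rich carbinol may also ionise and fragment if the buffer is exhausted. The fallback forms the same C4–C4a bond by two-electron aryne chemistry; it sets out from 9 and comes back at 12. Bromination of 9 at C5, the only activated ring position (NBS, MeCN, 0 °C, dark), should give 1-[3-bromo-5-(3,3-diethoxy-1-hydroxy-2,2-dimethylcyclobutyl)-2,6-dimethoxyphenyl]ethan-1-one F1. Mild ketal hydrolysis (PPTS, acetone/H2O), followed by retro-aldol opening of the resulting β-hydroxycyclobutanone (completed with K2CO3, MeOH), should give 1-(3-acetyl-5-bromo-2,4-dimethoxyphenyl)-4-methylpentane-1,3-dione F2. Treatment of F2 with lithium 2,2,6,6-tetramethylpiperidide (5 equiv, THF, −78 → 0 °C) should remove the only hydrogen ortho to bromine and expel bromide to give the C4a–C5 aryne F3 (drawn without its lithium enolate counter-ions). Its C4a is captured by the C4 carbanion of the diketone dianion in an intramolecular enolate–aryne cyclisation; the tether and the C6 methoxy group, which stabilises the aryl anion at C5, fix the regiochemistry, and protonation at C5 on work-up gives 12.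

Step 3. Lithiation may occur ortho to the alkoxide instead of between the methoxy groups, or the hindered aryllithium may be quenched by proton transfer from the amide, so that conversion stays low. The fallback carries the acetyl group in masked form through the aryl addition; it sets out from 4 and comes back at 9. Commercial 2',6'-dimethoxyacetophenone is brominated (NBS, MeCN, rt) to 1-(3-bromo-2,6-dimethoxyphenyl)ethan-1-one F4. Wittig methylenation (Ph3PCH3Br, KOtBu, toluene, reflux) gives 1-bromo-2,4-dimethoxy-3-(prop-1-en-2-yl)benzene F5. Bromine–lithium exchange (n-BuLi, THF, −78 °C) gives 2,4-dimethoxy-3-(prop-1-en-2-yl)phenyllithium F6, which adds to 4 to give 3,3-diethoxy-1-[2,4-dimethoxy-3-(prop-1-en-2-yl)phenyl]-2,2-dimethylcyclobutan-1-ol F7. Lemieux–Johnson cleavage of the isopropenyl group (OsO4 cat., NaIO4, 2,6-lutidine, dioxane/H2O) then unveils the acetyl group to give 9.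

Step 1. The zwitterion from ketene and ketene acetal may collapse by proton transfer to open-chain acylation products instead of closing the ring, or 4 may lose ethanol during isolation. The fallback uses a ketene–alkyne cycloaddition; it sets out from 3 (generated from 1 as in step 1) and comes back at 4. [2+2] Cycloaddition of 3 with commercial ethoxyacetylene (Et2O, 0 °C → rt) should give 3-ethoxy-4,4-dimethylcyclobut-2-en-1-one F8. Acid-catalysed conjugate addition of ethanol (anhydrous EtOH, cat. PPTS, rt), driven by excess alcohol and by relief of cyclobutene strain, should then give 4.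

**Further compounds**
F1 | step 4 | 1-[3-bromo-5-(3,3-diethoxy-1-hydroxy-2,2-dimethylcyclobutyl)-2,6-dimethoxyphenyl]ethan-1-one | CCOC1(OCC)CC(O)(c2cc(Br)c(OC)c(C(C)=O)c2OC)C1(C)C
F2 | step 4 | 1-(3-acetyl-5-bromo-2,4-dimethoxyphenyl)-4-methylpentane-1,3-dione | CC(C)C(=O)CC(=O)c1cc(Br)c(OC)c(C(C)=O)c1OC
F3 | step 4 | 1-(3-acetyl-2,4-dimethoxy-5,6-didehydrophenyl)-4-methylpentane-1,3-dione (aryne, drawn neutral) | CC(C)C(=O)CC(=O)C1=C(OC)C(C(C)=O)=C(OC)C#C1
F4 | step 3 | 1-(3-bromo-2,6-dimethoxyphenyl)ethan-1-one | CC(=O)c1c(OC)ccc(Br)c1OC
F5 | step 3 | 1-bromo-2,4-dimethoxy-3-(prop-1-en-2-yl)benzene | C=C(C)c1c(OC)ccc(Br)c1OC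
F6 | step 3 | 2,4-dimethoxy-3-(prop-1-en-2-yl)phenyllithium | [Li]c1ccc(OC)c(C(C)=C)c1OC
F7 | step 3 | 3,3-diethoxy-1-[2,4-dimethoxy-3-(prop-1-en-2-yl)phenyl]-2,2-dimethylcyclobutan-1-ol | CCOC1(OCC)CC(O)(c2ccc(OC)c(C(C)=C)c2OC)C1(C)C
F8 | step 1 | 3-ethoxy-4,4-dimethylcyclobut-2-en-1-one | CCOC1=CC(=O)C1(C)C
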